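**Plan** (target numbering, spiro[5.5]undecane: ring A C1 = CMe2, C2 = CHBr, C3 = CHOH, C4, C5 = C=CH2, spiro C6; ring B C7, C8 = CHBr, C9 = CClMe, C10, C11; intermediates use the same atom numbers)
Cuts, last to first: C3–H (ketone reduction); C2–Br and one C1 methyl (cuprate, then NBS, on an enone); C1–C2 (samarium aldol that closes ring A); C3–C4 (ene acylation of a C5 isopropenyl group); C9–Cl and C8–Br (bromolactone); ring B (Diels–Alder of isoprene 1 with diethyl methylidenemalonate 2).
Forward: ring B is made first; the two geminal carboxyl groups on C6 become C1 (acetyl) and C5 (isopropenyl); ring A is closed last, at C1–C2.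
Enabling feature: in 11 the C1 acetyl carbonyl sits on the quaternary C6, 1,5 to the C3 carbonyl of a bromomethyl ketone, so an enolate made at C2 by C–Br reduction can close only the six-membered ring A.
Stereochemistry: C6, C8 and C9 come from a desymmetrising bromolactonisation of a prochiral diacid (the carboxyl that becomes C5 delivers O to C9 on its own face, Br adds anti at C8, chloride later replaces O with retention). C2 comes from bromination of a regiodefined silyl enol ether under weak substrate control (epimerisable, so correctable). C3 comes from equatorial hydride delivery trans to Br.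

Key step: step 9

Remark: 2 is taken as the purchasable, stabilised monomer; any 3-methyl regioisomer accompanying 3 should give a different lactone in step 3 and be removed there.

Step 1
Reactants: 1 isoprene; 2 diethyl 2-methylidenepropanedioate
Product: 3 diethyl 4-methylcyclohex-3-ene-1,1-dicarboxylate
Conditions: neat, BHT (cat.), 60 °C, sealed tube
Reagents that add atoms: none
Why: Thermal Diels–Alder reaction of a doubly activated 1,1-disubstituted dienophile with a 2-substituted diene should favour the 1,4 ("para") adduct, which places the future C9 methyl 1,4 to the quaternary C6; no stereocentre is formed.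

Step 2
Reactants: 3 diethyl 4-methylcyclohex-3-ene-1,1-dicarboxylate
Product: 4 4-methylcyclohex-3-ene-1,1-dicarboxylic acid
Conditions: KOH, EtOH/H2O, 80 °C; then aq. HCl, 0 °C
Reagents that add atoms: potassium hydroxide, [K+].[OH-]
Why: Saponification of the geminal diester, with cold acidification to avoid malonic-acid decarboxylation, gives an achiral diacid whose two carboxyl groups are enantiotopic.

Step 3
Reactants: 4 4-methylcyclohex-3-ene-1,1-dicarboxylic acid
Product: 5 (1S,4R,6S)-6-bromo-1-methyl-3-oxo-2-oxabicyclo[2.2.2]octane-4-carboxylic acid (Br anti to the lactone bridge)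
Conditions: NBS (1.1 equiv), cinchona-alkaloid amino-thiocarbamate catalyst (10 mol %, pseudoenantiomer chosen to give 5), CHCl3/PhMe, −50 °C
Reagents that add atoms: N-bromosuccinimide, O=C1CCC(=O)N1Br
Why: Proposed new method: a bifunctional amino-thiocarbamate should activate NBS at sulfur while its quinuclidine holds a carboxylate, so the bromiranium ion forms on one enantiotopic face of the C8=C9 alkene and only the carboxyl group on the opposite face can reach the tertiary C9 through a boat, which turns face selection into group selection and sets C6, C8 and C9 (O on C9 syn to the attacking carboxyl, Br anti on C8) in one event; the closest known reaction type is the catalytic enantioselective bromolactonisation of trisubstituted alkenoic acids to δ-lactones, not yet shown for desymmetrisation of a geminal diacid.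

Step 4
Reactants: 5 (1S,4R,6S)-6-bromo-1-methyl-3-oxo-2-oxabicyclo[2.2.2]octane-4-carboxylic acid
Product: 6 methyl (1S,4R,6S)-6-bromo-1-methyl-3-oxo-2-oxabicyclo[2.2.2]octane-4-carboxylate
Conditions: TMSCHN2, PhMe/MeOH, 0 °C
Reagents that add atoms: (trimethylsilyl)diazomethane, C[Si](C)(C)C=[N+]=[N-]
Why: Mild O-methylation of the free acid leaves the lactone and the bromide untouched and masks the C1-side carboxyl as an ester that should survive steps 5 and 6.

Step 5
Reactants: 6 methyl (1S,4R,6S)-6-bromo-1-methyl-3-oxo-2-oxabicyclo[2.2.2]octane-4-carboxylate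
Product: 7 methyl (1R,3S,4S)-3-bromo-4-chloro-1-(chlorocarbonyl)-4-methylcyclohexane-1-carboxylate (Br and Cl trans; COCl cis to Cl)
Conditions: SOCl2, ZnCl2 (10 mol %), CH2Cl2, 40 °C; evaporate
Reagents that add atoms: thionyl chloride, O=S(Cl)Cl
Why: Zinc chloride-assisted SN1 opening of the tertiary alkyl–oxygen bond of the lactone to the ω-chloro acid chloride should deliver chloride to C9 through the C8 bromonium ion, that is anti to bromine and with net retention at C9, and conversion of the carboxyl to the acid chloride makes the opening irreversible.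

Step 6
Reactants: 7 methyl (1R,3S,4S)-3-bromo-4-chloro-1-(chlorocarbonyl)-4-methylcyclohexane-1-carboxylate
Product: 8 methyl (1S,3S,4S)-1-acetyl-3-bromo-4-chloro-4-methylcyclohexane-1-carboxylate
Conditions: Me2CuLi (from MeLi and CuI), Et2O, −78 °C
Reagents that add atoms: lithium dimethylcuprate, [Li+].C[Cu-]C
Why: Acid chlorides are converted to methyl ketones by lithium dimethylcuprate at −78 °C without over-addition, and the ester, the secondary bromide and the tertiary chloride should be inert under these conditions.

Step 7
Reactants: 8 methyl (1S,3S,4S)-1-acetyl-3-bromo-4-chloro-4-methylcyclohexane-1-carboxylate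
Product: 10 1-[(1S,3S,4S)-3-bromo-4-chloro-4-methyl-1-(prop-1-en-2-yl)cyclohexyl]ethan-1-one, via bis-methylenated enol ether 9 (not isolated)
Conditions: Cp2TiMe2 (4 equiv), PhMe/THF, 70 °C, dark; then 1 M HCl, THF, 0 °C
Reagents that add atoms: dimethyltitanocene, [CH3-].[CH3-].[Ti+4].c1cc[cH-]c1.c1cc[cH-]c1; water, O
Why: Petasis methylenation turns the ketone into the C5 isopropenyl group and the hindered ester into a methyl enol ether that dilute acid hydrolyses to the C1 methyl ketone, so the two carbonyl groups on C6 exchange roles under non-basic conditions and no stereocentre is touched.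

Step 8
Reactants: 10 1-[(1S,3S,4S)-3-bromo-4-chloro-4-methyl-1-(prop-1-en-2-yl)cyclohexyl]ethan-1-one
Product: 11 4-[(1S,3S,4S)-1-acetyl-3-bromo-4-chloro-4-methylcyclohexyl]-1-bromopent-4-en-2-one
Conditions: BrCH2COCl, EtAlCl2 (2.5 equiv), CH2Cl2, −78 → −40 °C
Reagents that add atoms: bromoacetyl chloride, O=C(Cl)CBr
Why: In this Lewis-acid-promoted ene-type Friedel–Crafts acylation the acyl chloride complex attacks the terminal CH2 of the isopropenyl group and the only allylic hydrogens, those of its methyl group, are transferred, so the C5=CH2 unit should emerge deconjugated; EtAlCl2 removes HCl as ethane and any reversible ionisation at C9 returns the same trans bromochloride through the bromonium ion.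

Step 9
Reactants: 11 4-[(1S,3S,4S)-1-acetyl-3-bromo-4-chloro-4-methylcyclohexyl]-1-bromopent-4-en-2-one
Product: 13 (6S,8S,9S)-8-bromo-9-chloro-1-hydroxy-1,9-dimethyl-5-methylidenespiro[5.5]undecan-3-one (both C1 epimers), via samarium enolate 12 (not isolated)
Conditions: SmI2 (2.2 equiv), THF, −78 °C; then sat. aq. NH4Cl
Reagents that add atoms: none
Why: Two single-electron transfers from divalent samarium cleave the C2–Br bond of 11 and give the trivalent samarium enolate 12 regiospecifically at C2, which adds through a chelated six-membered transition state to the C1 acetyl carbonyl held on C6. The closest known reaction type is the SmI2-promoted intramolecular Reformatsky-type aldol cyclisation of α-halo carbonyl compounds onto ketones. Ring A closes in a 6-(enolendo)-exo-trig mode, the only six-membered option because C6 carries no hydrogen and closure from C4 would give a four-membered ring. The new carbinol centre C1 forms as an inconsequential epimer mixture (it becomes sp2 in step 10), and C6, C8 and C9 are not involved. The step needs the enolate at C2 and not at the more acidic, doubly activated C4, which the position of the bromine atom secures, and it needs reduction of the α-keto C–Br bond in preference to the ring-B C8–Br and C9–Cl bonds, which the much easier reduction of an α-bromo ketone secures at −78 °C without HMPA.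

Step 10
Reactants: 13 (6S,8S,9S)-8-bromo-9-chloro-1-hydroxy-1,9-dimethyl-5-methylidenespiro[5.5]undecan-3-one
Product: 14 (6S,8S,9S)-8-bromo-9-chloro-1,9-dimethyl-5-methylidenespiro[5.5]undec-1-en-3-one
Conditions: Martin sulfurane, CH2Cl2, 0 °C → rt
Reagents that add atoms: none
Why: Dehydration of the tertiary β-hydroxy ketone with Martin sulfurane under neutral conditions should remove the more acidic C2 hydrogen and give the conjugated enone without a base that could move the C5 exocyclic alkene into conjugation.

Step 11
Reactants: 14 (6S,8S,9S)-8-bromo-9-chloro-1,9-dimethyl-5-methylidenespiro[5.5]undec-1-en-3-one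
Product: 16 (2S,6S,8S,9S)-2,8-dibromo-9-chloro-1,1,9-trimethyl-5-methylidenespiro[5.5]undecan-3-one, via trimethylsilyl enol ether 15 (not isolated)
Conditions: Me2CuLi (from MeLi and CuI), TMSCl, THF/Et2O, −78 → −30 °C; non-aqueous work-up; then NBS, THF, −78 °C
Reagents that add atoms: lithium dimethylcuprate, [Li+].C[Cu-]C; N-bromosuccinimide, O=C1CCC(=O)N1Br
Why: TMSCl-accelerated conjugate addition of the methyl cuprate to the β-methyl enone builds the C1 gem-dimethyl quaternary carbon next to C6 and gives the C2=C3 silyl enol ether regiospecifically, which NBS brominates at C2; C2 is set under weak substrate control because the two ring-B methylenes on C6 differ only beyond their β-carbons, so the (2R) epimer is expected alongside and is separated and recycled through the enol (cat. HBr).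

Step 12
Reactants: 16 (2S,6S,8S,9S)-2,8-dibromo-9-chloro-1,1,9-trimethyl-5-methylidenespiro[5.5]undecan-3-one
Product: 17 (2S,3R,6S,8S,9S)-2,8-dibromo-9-chloro-1,1,9-trimethyl-5-methylidenespiro[5.5]undecan-3-ol
Conditions: i-Bu2AlH (DIBAL-H), CH2Cl2, −78 °C; Rochelle salt work-up
Reagents that add atoms: none
Why: In the DIBAL-H reduction of the α-bromo ketone the axial C1 methyl blocks axial attack at C3, so hydride should enter equatorially and give the axial alcohol cis to the equatorial C2 bromine (3R), while the alkene and the alkyl halides are inert at −78 °C.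

**Compound list**
1 | isoprene (2-methylbuta-1,3-diene) | C=CC(C)=C | starting material
2 | diethyl 2-methylidenepropanedioate | C=C(C(=O)OCC)C(=O)OCC | starting material
3 | diethyl 4-methylcyclohex-3-ene-1,1-dicarboxylate | CCOC(=O)C1(C(=O)OCC)CCC(C)=CC1 | intermediate
4 | 4-methylcyclohex-3-ene-1,1-dicarboxylic acid | OC(=O)C1(C(=O)O)CCC(C)=CC1 | intermediate
5 | (1S,4R,6S)-6-bromo-1-methyl-3-oxo-2-oxabicyclo[2.2.2]octane-4-carboxylic acid | OC(=O)[C@@]1(C(=O)O3)CC[C@@]3(C)[C@@H](Br)C1 | intermediate
6 | methyl (1S,4R,6S)-6-bromo-1-methyl-3-oxo-2-oxabicyclo[2.2.2]octane-4-carboxylate | COC(=O)[C@@]1(C(=O)O3)CC[C@@]3(C)[C@@H](Br)C1 | intermediate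
7 | methyl (1R,3S,4S)-3-bromo-4-chloro-1-(chlorocarbonyl)-4-methylcyclohexane-1-carboxylate | COC(=O)[C@@]1(C(=O)Cl)CC[C@](C)(Cl)[C@@H](Br)C1 | intermediate
8 | methyl (1S,3S,4S)-1-acetyl-3-bromo-4-chloro-4-methylcyclohexane-1-carboxylate | COC(=O)[C@@]1(C(C)=O)CC[C@](C)(Cl)[C@@H](Br)C1 | intermediate
9 | (1S,2S,4S)-2-bromo-1-chloro-4-(1-methoxyethenyl)-1-methyl-4-(prop-1-en-2-yl)cyclohexane | COC(=C)[C@@]1(C(C)=C)CC[C@](C)(Cl)[C@@H](Br)C1 | intermediate
10 | 1-[(1S,3S,4S)-3-bromo-4-chloro-4-methyl-1-(prop-1-en-2-yl)cyclohexyl]ethan-1-one | CC(=O)[C@@]1(C(C)=C)CC[C@](C)(Cl)[C@@H](Br)C1 | intermediate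
11 | 4-[(1S,3S,4S)-1-acetyl-3-bromo-4-chloro-4-methylcyclohexyl]-1-bromopent-4-en-2-one | CC(=O)[C@@]1(C(=C)CC(=O)CBr)CC[C@](C)(Cl)[C@@H](Br)C1 | intermediate
12 | diiodosamarium enolate of 11 (O–Sm on the C3 oxygen, C2=C3 double bond; trivalent samarium) | CC(=O)[C@@]1(C(=C)CC(=C)O[Sm](I)I)CC[C@](C)(Cl)[C@@H](Br)C1 | intermediate
13 | (6S,8S,9S)-8-bromo-9-chloro-1-hydroxy-1,9-dimethyl-5-methylidenespiro[5.5]undecan-3-one (C1 epimers) | CC2(O)CC(=O)CC(=C)[C@@]21CC[C@](C)(Cl)[C@@H](Br)C1 | intermediate
14 | (6S,8S,9S)-8-bromo-9-chloro-1,9-dimethyl-5-methylidenespiro[5.5]undec-1-en-3-one | CC2=CC(=O)CC(=C)[C@@]21CC[C@](C)(Cl)[C@@H](Br)C1 | intermediate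
15 | {[(6S,8S,9S)-8-bromo-9-chloro-1,1,9-trimethyl-5-methylidenespiro[5.5]undec-2-en-3-yl]oxy}trimethylsilane | CC2(C)C=C(O[Si](C)(C)C)CC(=C)[C@@]21CC[C@](C)(Cl)[C@@H](Br)C1 | intermediate
16 | (2S,6S,8S,9S)-2,8-dibromo-9-chloro-1,1,9-trimethyl-5-methylidenespiro[5.5]undecan-3-one | C=C1CC(=O)[C@@H](Br)C(C)(C)[C@]12CC[C@](C)(Cl)[C@@H](Br)C2 | intermediate
17 | (2S,3R,6S,8S,9S)-2,8-dibromo-9-chloro-1,1,9-trimethyl-5-methylidenespiro[5.5]undecan-3-ol | C=C1C[C@@H](O)[C@@H](Br)C(C)(C)[C@]12CC[C@](C)(Cl)[C@@H](Br)C2 | target

Total step count: 12. Longest linear sequence: 12 steps (1 and 2 to 17).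

**Steps most likely to fail**

Step 3 (Proposed new method). The catalyst may discriminate the two alkene faces poorly, and some closure at the secondary C8 to a five-membered lactone may compete. The fallback sets out from 4: NBS and NaHCO3 in THF/H2O at 0 °C should give the racemic bromolactone acid F1. This is resolved by fractional crystallisation from EtOAc/EtOH as the 1-phenylethanaminium salt of 5 F2, using whichever enantiomer of the amine brings 5 out of solution. Acidification with 1 M HCl returns to the route at 5. The enantiomer left in the mother liquor can be returned to 4 by reductive elimination with Zn in AcOH.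

Step 11. Facial discrimination in the bromination of 15 is expected to be weak, and deprotonation at the doubly activated C4 may compete with the slow conjugate addition at the hindered β-carbon. The fallback sets out from 16 obtained together with its C2 epimer, (2R,6S,8S,9S)-2,8-dibromo-9-chloro-1,1,9-trimethyl-5-methylidenespiro[5.5]undecan-3-one F3. The mixture is submitted to an enzymatic dynamic reductive kinetic resolution: a ketoreductase picked from a commercial panel for (3R) delivery, NADPH recycled with glucose dehydrogenase and glucose, phosphate buffer pH 7.5, DMSO co-solvent, 30 °C. The two bromoketones interconvert through the enol while only the (2S) ketone is reduced, so the material should converge on 17, where the fallback rejoins the route.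

Step 8. The alkene position may be lost by elimination from an intermediate β-chloro ketone, the acetyl enol may be acylated, or C9–Cl may ionise under the aluminium Lewis acid. The fallback sets out from 10: a Me2AlCl-promoted carbonyl-ene reaction with 2-oxoethyl benzoate (CH2Cl2, −78 °C) should give 4-[(1S,3S,4S)-1-acetyl-3-bromo-4-chloro-4-methylcyclohexyl]-2-hydroxypent-4-en-1-yl benzoate F4 as carbinol epimers. Dess–Martin periodinane then gives the α-benzoyloxy ketone 4-[(1S,3S,4S)-1-acetyl-3-bromo-4-chloro-4-methylcyclohexyl]-2-oxopent-4-en-1-yl benzoate F5. SmI2 (THF, −78 °C) cleaves its α-C–O bond to the same samarium enolate 12, and the route is rejoined at 13.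

**Further compounds**
F1 | step 3 | racemic 6-bromo-1-methyl-3-oxo-2-oxabicyclo[2.2.2]octane-4-carboxylic acid (5 and its enantiomer) | OC(=O)[C@@]1(C(=O)O3)CC[C@@]3(C)[C@@H](Br)C1.OC(=O)[C@]1(C(=O)O3)CC[C@]3(C)[C@H](Br)C1
F2 | step 3 | 1-phenylethanaminium salt of 5 (the cation, a single enantiomer, is drawn without its configuration) | [O-]C(=O)[C@@]1(C(=O)O3)CC[C@@]3(C)[C@@H](Br)C1.CC([NH3+])c1ccccc1
F3 | step 11 | (2R,6S,8S,9S)-2,8-dibromo-9-chloro-1,1,9-trimethyl-5-methylidenespiro[5.5]undecan-3-one | C=C1CC(=O)[C@H](Br)C(C)(C)[C@]12CC[C@](C)(Cl)[C@@H](Br)C2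
F4 | step 8 | 4-[(1S,3S,4S)-1-acetyl-3-bromo-4-chloro-4-methylcyclohexyl]-2-hydroxypent-4-en-1-yl benzoate (carbinol epimers) | CC(=O)[C@@]1(C(=C)CC(O)COC(=O)c2ccccc2)CC[C@](C)(Cl)[C@@H](Br)C1
F5 | step 8 | 4-[(1S,3S,4S)-1-acetyl-3-bromo-4-chloro-4-methylcyclohexyl]-2-oxopent-4-en-1-yl benzoate | CC(=O)[C@@]1(C(=C)CC(=O)COC(=O)c2ccccc2)CC[C@](C)(Cl)[C@@H](Br)C1
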